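The oxocane is cut at C6–C7 (chain numbering: C1 alkyne CH to C15 ethyl CH3). The feature exploited is ring carbon C6. It is bonded to the ring oxygen, flanked by oxygen-bearing C7 and extended by the C5–C4 arm, which is what results when a C7 acyl radical attacks the β-carbon of an acrylate hung on O12. One operation forms C6–C7, closes the eight-membered ring and sets C6 cis to C12. The precursor is an open-chain C7 phenylselenoester with an (E)-β-alkoxyacrylate on O12, a cis-dioxolane on C9/C10 and a silyl ether on C13. The C9/C10 diol is installed on a δ-lactone that ties up O12, so C12 directs the osmylation.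

Key step: step 13

Remark: TBS = tert-butyldimethylsilyl, TIPS = triisopropylsilyl. Locants C1–C15 and O12 refer to the target chain in every intermediate, and CIP letters quoted with these locants hold for that intermediate.

Step 1
Reactants: 1 (±)-pent-1-en-3-ol
Product: 2 (2R,3S)-1,2-epoxypentan-3-ol (C12 R; C13 S)
Conditions: Ti(OiPr)4 (10 mol %), L-(+)-DIPT (12 mol %), t-BuOOH (0.45 equiv), 4 Å MS, CH2Cl2, −20 °C
Reagents that add atoms: tert-butyl hydroperoxide, CC(C)(C)OO
Why: Sharpless kinetic-resolution epoxidation: with L-(+)-DIPT the (S)-alcohol is the fast-reacting enantiomer and takes oxygen on the alkene face that gives the erythro epoxy alcohol, so C13 (S) is selected and C12 (R) is created under reagent control, while the slow (R)-alcohol stays unchanged and is removed by chromatography.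

Step 2
Reactants: 2 (2R,3S)-1,2-epoxypentan-3-ol
Product: 3 (2R,3S)-3-(TBS-oxy)-1,2-epoxypentane
Conditions: TBSCl, imidazole, DMF, 0 °C to rt
Reagents that add atoms: tert-butyldimethylsilyl chloride, CC(C)(C)[Si](C)(C)Cl
Why: Imidazole-promoted O-silylation works on this unhindered secondary alcohol without a strong base, so Payne rearrangement of the epoxy alcohol is avoided and no stereocentre is touched.

Step 3
Reactants: 3 (2R,3S)-3-(TBS-oxy)-1,2-epoxypentane; 4 ethyl propiolate
Product: 6 ethyl (5R,6S)-6-(TBS-oxy)-5-hydroxyoct-2-ynoate, via lithium ethyl propiolate 5 (not isolated)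
Conditions: 4, n-BuLi, THF, −78 °C; BF3·OEt2; then 3, −78 °C
Reagents that add atoms: none
Why: Yamaguchi–Hirao alkynylation: the BF3-activated terminal epoxide is opened by the acetylide at its unhindered CH2 (C11) in an SN2 process, which forms C10–C11 and leaves the C12–O bond and its configuration intact.

Step 4
Reactants: 6 ethyl (5R,6S)-6-(TBS-oxy)-5-hydroxyoct-2-ynoate
Product: 8 (6R)-6-[(1S)-1-(TBS-oxy)propyl]-5,6-dihydro-2H-pyran-2-one, via (Z)-hydroxy enoate 7 (not isolated)
Conditions: H2 (1 atm), Pd/CaCO3 poisoned with Pb(OAc)2, quinoline, EtOAc, rt; filter; PPTS (cat.), toluene, 80 °C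
Reagents that add atoms: none
Why: Lindlar semihydrogenation gives the (Z)-enoate, whose geometry places the C12 hydroxyl next to the ester so that mild acid closes the δ-lactone, which masks O12 and provides a ring template for the next step.

Step 5
Reactants: 8 (6R)-6-[(1S)-1-(TBS-oxy)propyl]-5,6-dihydro-2H-pyran-2-one
Product: 9 (3S,4S,6R)-3,4-dihydroxy-6-[(1S)-1-(TBS-oxy)propyl]oxan-2-one (cis-diol at C9/C10 trans to the C13 side chain)
Conditions: OsO4 (cat.), NMO, acetone–H2O, rt
Reagents that add atoms: N-methylmorpholine N-oxide, C[N+]1([O-])CCOCC1; water, O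
Why: Upjohn syn-dihydroxylation of a 6-substituted 5,6-dihydropyran-2-one, a substrate class known to react anti to the C6 substituent: in the half-chair with the bulky side chain pseudo-equatorial, OsO4 adds anti to the pseudo-axial C11–H on the face away from that chain, which sets C9 and C10 together by relay from C12.

Step 6
Reactants: 9 (3S,4S,6R)-3,4-dihydroxy-6-[(1S)-1-(TBS-oxy)propyl]oxan-2-one
Product: 10 3,4-O-isopropylidene derivative of 9 (cis-fused dioxolane on the δ-lactone)
Conditions: Me2C(OMe)2, PPTS (cat.), acetone, rt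
Reagents that add atoms: 2,2-dimethoxypropane, COC(C)(C)OC
Why: Acid-catalysed transketalisation of a cis-vicinal ring diol is fast, and because O12 is still the lactone oxygen no competing 1,3-dioxane across O10/O12 can form.

Step 7
Reactants: 10 acetonide lactone
Product: 11 acetonide lactol (C8 hemiacetal; anomer mixture)
Conditions: i-Bu2AlH (DIBAL-H, 1.1 equiv), CH2Cl2, −78 °C
Reagents that add atoms: none
Why: Partial lactone reduction with DIBAL-H stops at the cold, stable aluminium hemiacetal, which gives the lactol on work-up while the silyl ether and acetonide are inert.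

Step 8
Reactants: 11 acetonide lactol
Product: 12 (2R,3S)-3-(TBS-oxy)-1-[(4S,5R)-2,2-dimethyl-5-vinyl-1,3-dioxolan-4-yl]pentan-2-ol
Conditions: Ph3PCH3Br (3.0 equiv), KN(SiMe3)2 (2.8 equiv), THF, 0 °C to rt
Reagents that add atoms: methyltriphenylphosphonium bromide, C[P+](c1ccccc1)(c1ccccc1)c1ccccc1.[Br-]
Why: Wittig methylenation of a 2,3-O-isopropylidene lactol through its open hydroxy-aldehyde form adds C7 and releases the C12 hydroxyl as the only free OH; keeping the phosphonium salt in excess over the base leaves no strong base, which guards against C9 epimerisation and a silyl shift from O13 to O12.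

Step 9
Reactants: 12 vinyl dioxolane alcohol; 4 ethyl propiolate
Product: 13 ethyl (E)-3-alkoxyacrylate of 12 on O12 (9R,10S,12R,13S)
Conditions: 4, N-methylmorpholine, CH2Cl2, rt
Reagents that add atoms: none
Why: Amine-catalysed oxa-Michael addition of the single free hydroxyl to the propiolate gives the (E)-β-alkoxyacrylate under nearly neutral conditions that touch no stereocentre and cause no silyl migration.

Step 10
Reactants: 13 alkoxyacrylate alkene
Product: 15 C7 primary alcohol (2-hydroxyethyl group on the dioxolane at C9), via B-alkyl-9-BBN adduct 14 (not isolated)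
Conditions: 9-BBN, THF, 0 °C to rt; NaBO3·4H2O, H2O, rt
Reagents that add atoms: sodium perborate (used as the tetrahydrate), [Na+].[O-]OB=O
Why: Brown hydroboration–oxidation: 9-BBN places boron on the terminal carbon C7 of the monosubstituted alkene far faster than it reacts with the push–pull 1,2-disubstituted alkoxyacrylate, and perborate oxidises the C–B bond without harming the ester.

Step 11
Reactants: 15 C7 primary alcohol
Product: 17 C7 carboxylic acid, via C7 aldehyde 16 (not isolated)
Conditions: TEMPO (cat.), PhI(OAc)2, MeCN–H2O, rt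
Reagents that add atoms: water, O
Why: Oxoammonium-mediated oxidation (TEMPO/PhI(OAc)2) takes the primary alcohol through the aldehyde hydrate to the acid in a weakly acidic medium that spares acetonide, silyl ether and alkoxyacrylate.

Step 12
Reactants: 17 C7 carboxylic acid
Product: 18 C7 phenylselenoester bearing the O12 (E)-β-alkoxyacrylate, the C9/C10 acetonide and the C13 TBS ether (9R,10S,12R,13S)
Conditions: (PhSe)2, n-Bu3P, CH2Cl2, rt
Reagents that add atoms: diphenyl diselenide, c1ccccc1[Se][Se]c1ccccc1
Why: Phosphine/diselenide activation turns the acid into an acyloxyphosphonium salt that is captured by selenolate, a standard base-free selenoester synthesis that the poorly electrophilic alkoxyacrylate tolerates.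

Step 13
Reactants: 18 C7 phenylselenoester
Product: 19 ethyl 2-(cis-2,8-disubstituted 3-oxo-oxocan-2-yl)acetate fused to the acetonide (6R,9R,10S,12R,13S; both side chains on one ring face and the dioxolane on the other)
Conditions: (Me3Si)3SiH and Et3B added slowly, air, benzene (about 0.003 M), rt
Reagents that add atoms: none
Why: Ethyl radicals from Et3B/O2 start a chain in which (Me3Si)3Si• removes PhSe from 18, the nucleophilic σ-acyl radical at C7 attacks the electron-poor β-carbon C6, and the ester-stabilised C5 radical takes hydrogen from the silane. The closest known reaction type is the acyl selenide/β-alkoxyacrylate radical cyclisation that gives cis-disubstituted five- to seven-membered oxacycloalkan-3-ones, carried here one ring size further. The oxocane closes in the 8-exo-trig mode, with C6–C7 formed and C5 left outside the ring. C6 is controlled by C12: allylic strain keeps the enol ether s-trans with the C12–H in its plane, and closure with the C5 arm and the C13 chain both pseudo-equatorial places them cis across the ether oxygen, giving (6R). The step needs cyclisation to outrun hydrogen transfer to the acyl radical and loss of CO, and attack at C6 rather than C5; high dilution, the sluggish hydrogen donor (Me3Si)3SiH, room-temperature initiation (a primary-alkyl acyl radical sheds CO slowly) and polarity matching serve this. In the substrate the cis-fused dioxolane holds the C8–C9–C10–C11 torsion near that of a Z-alkene, removes rotors and folds C7 towards C6.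

Step 14
Reactants: 19 oxocan-3-one
Product: 20 (7R)-hydroxy ester (6R,7R,9R,10S,12R,13S; OH cis to the C5 arm)
Conditions: LiBH(s-Bu)3 (L-Selectride), THF, −78 °C
Reagents that add atoms: none
Why: Bulky-hydride ketone reduction: the reagent approaches C7 from the side away from the C5 arm on neighbouring C6, so the new hydroxyl ends up cis to that arm (7R), and the cold quench limits attack of the alkoxide on the ester.

Step 15
Reactants: 20 (7R)-hydroxy ester
Product: 21 7,13-bis-TBS ether ester
Conditions: TBSOTf, 2,6-lutidine, CH2Cl2, −78 to 0 °C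
Reagents that add atoms: tert-butyldimethylsilyl triflate, CC(C)(C)[Si](C)(C)OS(=O)(=O)C(F)(F)F
Why: Silyl triflate/lutidine silylation caps the hindered secondary alcohol quickly at low temperature, before it can lactonise on to the C4 ester, and leaves the acetonide alone.

Step 16
Reactants: 21 bis-TBS ether ester
Product: 22 C4 aldehyde (6R,7R,9R,10S,12R,13S)
Conditions: i-Bu2AlH (DIBAL-H, 1.1 equiv), CH2Cl2, −78 °C
Reagents that add atoms: none
Why: Partial ester reduction with DIBAL-H stops at the aluminium hemiacetal, here also stabilised by coordination to the ring oxygen, and releases the aldehyde only on work-up.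

Step 17
Reactants: 23 1-(triisopropylsilyl)propyne
Product: 25 1,3-bis(triisopropylsilyl)propyne, via lithiated silylpropyne 24 (not isolated)
Conditions: n-BuLi, THF, −20 °C; TIPSOTf, −78 °C to rt
Reagents that add atoms: triisopropylsilyl triflate, CC(C)[Si](C(C)C)(C(C)C)OS(=O)(=O)C(F)(F)F
Why: Propargylic lithiation followed by C-silylation: the acidic CH3 next to the silylalkyne is deprotonated cleanly and the anion is trapped by the silyl triflate at the propargylic carbon.

Step 18
Reactants: 22 C4 aldehyde; 25 1,3-bis(triisopropylsilyl)propyne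
Product: 27 (3Z)-1-TIPS-enyne with 7,13-bis-TBS ethers and the acetonide, via lithiated bis-silylpropyne 26 (not isolated)
Conditions: 25, n-BuLi, THF, −20 °C; then 22, −78 °C to rt
Reagents that add atoms: none
Why: Peterson olefination: the silyl-stabilised propargyl anion adds to the aldehyde faster than it enolises it at −78 °C, and the two bulky silyl groups steer the addition to the adduct whose spontaneous syn loss of silanolate gives the (Z)-enyne, adding C1–C3 in one step.

Step 19
Reactants: 27 (3Z)-1-TIPS-enyne
Product: 28 (3Z)-enyne 7,13-diol 9,10-acetonide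
Conditions: Bu4NF, THF, 0 °C to rt
Reagents that add atoms: none
Why: Fluoride-driven desilylation cleaves both O–Si bonds and the C(sp)–Si bond in one operation because of the strong Si–F bond, while acetonide, ring ether and enyne are inert.

Step 20
Reactants: 28 enyne diol acetonide
Product: 29 7,13-diacetate 9,10-acetonide
Conditions: Ac2O, pyridine, DMAP (cat.), CH2Cl2, rt
Reagents that add atoms: acetic anhydride, CC(=O)OC(C)=O
Why: DMAP-catalysed acylation esterifies the only two free hydroxyls, O7 and O13, with retention, since O9 and O10 are still locked in the ketal.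

Step 21
Reactants: 29 diacetate acetonide
Product: 30 target (6R,7R,9R,10S,12R,13S; 3Z)
Conditions: AcOH–H2O (4:1), 40 °C
Reagents that add atoms: none
Why: Acid-catalysed ketal hydrolysis frees the C9/C10 cis-diol, and in aqueous acetic acid the acetates and the enyne persist and acyl migration, which is base-promoted, stays slow.

Compound list
1 | (±)-pent-1-en-3-ol | C=CC(O)CC | starting material
2 | (2R,3S)-1,2-epoxypentan-3-ol | CC[C@H](O)[C@H]1CO1 | intermediate
3 | (2R,3S)-3-(TBS-oxy)-1,2-epoxypentane | CC[C@H](O[Si](C)(C)C(C)(C)C)[C@H]1CO1 | intermediate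
4 | ethyl propiolate | C#CC(=O)OCC | starting material
5 | lithium ethyl propiolate | [Li]C#CC(=O)OCC | intermediate
6 | ethyl (5R,6S)-6-(TBS-oxy)-5-hydroxyoct-2-ynoate | CCOC(=O)C#CC[C@@H](O)[C@H](CC)O[Si](C)(C)C(C)(C)C | intermediate
7 | ethyl (2Z,5R,6S)-6-(TBS-oxy)-5-hydroxyoct-2-enoate | CCOC(=O)/C=C\C[C@@H](O)[C@H](CC)O[Si](C)(C)C(C)(C)C | intermediate
8 | (6R)-6-[(1S)-1-(TBS-oxy)propyl]-5,6-dihydro-2H-pyran-2-one | CC[C@H](O[Si](C)(C)C(C)(C)C)[C@H]1CC=CC(=O)O1 | intermediate
9 | (3S,4S,6R)-3,4-dihydroxy-6-[(1S)-1-(TBS-oxy)propyl]oxan-2-one | CC[C@H](O[Si](C)(C)C(C)(C)C)[C@H]1C[C@H](O)[C@H](O)C(=O)O1 | intermediate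
10 | 3,4-O-isopropylidene derivative of 9 | CC[C@H](O[Si](C)(C)C(C)(C)C)[C@H]1C[C@@H]2OC(C)(C)O[C@@H]2C(=O)O1 | intermediate
11 | lactol of 10 (C8 hemiacetal, anomer mixture) | CC[C@H](O[Si](C)(C)C(C)(C)C)[C@H]1C[C@@H]2OC(C)(C)O[C@@H]2C(O)O1 | intermediate
12 | (2R,3S)-3-(TBS-oxy)-1-[(4S,5R)-2,2-dimethyl-5-vinyl-1,3-dioxolan-4-yl]pentan-2-ol | O[C@@H]([C@H](CC)O[Si](C)(C)C(C)(C)C)C[C@@H]1OC(C)(C)O[C@@H]1C=C | intermediate
13 | O12 ethyl (E)-β-alkoxyacrylate of 12 | CCOC(=O)/C=C/O[C@@H]([C@H](CC)O[Si](C)(C)C(C)(C)C)C[C@@H]1OC(C)(C)O[C@@H]1C=C | intermediate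
14 | B-alkyl-9-BBN adduct of 13 (boron on C7) | CCOC(=O)/C=C/O[C@@H]([C@H](CC)O[Si](C)(C)C(C)(C)C)C[C@@H]1OC(C)(C)O[C@@H]1CCB1C2CCCC1CCC2 | intermediate
15 | C7 primary alcohol | CCOC(=O)/C=C/O[C@@H]([C@H](CC)O[Si](C)(C)C(C)(C)C)C[C@@H]1OC(C)(C)O[C@@H]1CCO | intermediate
16 | C7 aldehyde | CCOC(=O)/C=C/O[C@@H]([C@H](CC)O[Si](C)(C)C(C)(C)C)C[C@@H]1OC(C)(C)O[C@@H]1CC=O | intermediate
17 | C7 carboxylic acid | CCOC(=O)/C=C/O[C@@H]([C@H](CC)O[Si](C)(C)C(C)(C)C)C[C@@H]1OC(C)(C)O[C@@H]1CC(=O)O | intermediate
18 | C7 phenylselenoester (key-step precursor) | CCOC(=O)/C=C/O[C@@H]([C@H](CC)O[Si](C)(C)C(C)(C)C)C[C@@H]1OC(C)(C)O[C@@H]1CC(=O)[Se]c1ccccc1 | intermediate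
19 | cis-2,8-disubstituted oxocan-3-one fused to the acetonide (key-step product) | CCOC(=O)C[C@H]1O[C@@H]([C@H](CC)O[Si](C)(C)C(C)(C)C)C[C@@H]2OC(C)(C)O[C@@H]2CC1=O | intermediate
20 | (7R)-hydroxy ester | CCOC(=O)C[C@H]1O[C@@H]([C@H](CC)O[Si](C)(C)C(C)(C)C)C[C@@H]2OC(C)(C)O[C@@H]2C[C@H]1O | intermediate
21 | 7,13-bis-TBS ether ester | CCOC(=O)C[C@H]1O[C@@H]([C@H](CC)O[Si](C)(C)C(C)(C)C)C[C@@H]2OC(C)(C)O[C@@H]2C[C@H]1O[Si](C)(C)C(C)(C)C | intermediate
22 | C4 aldehyde | O=CC[C@H]1O[C@@H]([C@H](CC)O[Si](C)(C)C(C)(C)C)C[C@@H]2OC(C)(C)O[C@@H]2C[C@H]1O[Si](C)(C)C(C)(C)C | intermediate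
23 | 1-(triisopropylsilyl)propyne | CC#C[Si](C(C)C)(C(C)C)C(C)C | starting material
24 | 3-lithio-1-(triisopropylsilyl)propyne | [Li]CC#C[Si](C(C)C)(C(C)C)C(C)C | intermediate
25 | 1,3-bis(triisopropylsilyl)propyne | CC(C)[Si](C(C)C)(C(C)C)CC#C[Si](C(C)C)(C(C)C)C(C)C | intermediate
26 | 3-lithio-1,3-bis(triisopropylsilyl)propyne | [Li]C(C#C[Si](C(C)C)(C(C)C)C(C)C)[Si](C(C)C)(C(C)C)C(C)C | intermediate
27 | (3Z)-1-TIPS-enyne, 7,13-bis-TBS ether, 9,10-acetonide | CC(C)[Si](C(C)C)(C(C)C)C#C/C=C\C[C@H]1O[C@@H]([C@H](CC)O[Si](C)(C)C(C)(C)C)C[C@@H]2OC(C)(C)O[C@@H]2C[C@H]1O[Si](C)(C)C(C)(C)C | intermediate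
28 | (3Z)-enyne 7,13-diol 9,10-acetonide | C#C/C=C\C[C@H]1O[C@@H]([C@H](CC)O)C[C@@H]2OC(C)(C)O[C@@H]2C[C@H]1O | intermediate
29 | (3Z)-enyne 7,13-diacetate 9,10-acetonide | C#C/C=C\C[C@H]1O[C@@H]([C@H](CC)OC(C)=O)C[C@@H]2OC(C)(C)O[C@@H]2C[C@H]1OC(C)=O | intermediate
30 | CNP0314743.1 | C#C/C=C\C[C@H]1O[C@@H]([C@H](CC)OC(C)=O)C[C@H](O)[C@H](O)C[C@H]1OC(C)=O | target

Total step count: 21. Longest linear sequence: 20 (steps 1–16 and 18–21; step 17 is a side branch).

Steps most likely to fail

1. Step 13.
- What may go wrong: closure of the eight-membered ring may be slower than hydrogen transfer from the silane to the acyl radical, or slower than loss of CO. Open-chain material would then form instead of the ring.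
- Fallback: the same C6–C7 bond is made from a ketyl instead of an acyl radical. It sets out from alcohol 15. Dess–Martin periodinane (NaHCO3, CH2Cl2) stops at the C7 aldehyde 16, which is now isolated.
- SmI2 (excess) and MeOH in THF at 0 °C reduce 16 to the ketyl, which adds to C6 while trivalent samarium ties the ketyl oxygen to the ester carbonyl.
- There is no chain-carrying hydrogen donor to intercept the radical and no CO to lose. This reductive aldehyde/β-alkoxyacrylate cyclisation is established for oxanes and oxepanes.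
- It should give the 6,7-trans product, 7-epi-hydroxy ester F1. A second Dess–Martin oxidation comes back to the route at ketone 19.

2. Step 14.
- What may go wrong: hydride delivery to a flexible eight-membered ketone may show poor or reversed facial selectivity.
- Fallback: C7 is then set by substitution with inversion instead of by facial choice. It sets out from ketone 19, which is reduced with whichever hydride favours the other face (for example NaBH4, MeOH, low temperature) to 7-epi-hydroxy ester F1, the same alcohol that the samarium route delivers.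
- A Mitsunobu reaction (4-nitrobenzoic acid, PPh3, DIAD, toluene) inverts C7 and gives (7R)-4-nitrobenzoate F2.
- K2CO3 in EtOH at 0 °C cleaves the activated aryl ester much faster than the ethyl ester. The route is rejoined at alcohol 20, which is silylated at once.

3. Step 18.
- What may go wrong: the lithium reagent may enolise the β-alkoxy aldehyde, which leads to β-elimination of the ring oxygen, or the Z selectivity of the elimination may erode.
- Fallback: the enyne is built in two stages through a vinyl iodide. It sets out from aldehyde 22.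
- Stork–Zhao olefination ([Ph3PCH2I]I, NaN(SiMe3)2, THF–DMPU, −78 °C) uses a less basic ylide and should give (Z)-vinyl iodide F3.
- Sonogashira coupling with trimethylsilylacetylene (Pd(PPh3)4, CuI, i-Pr2NH, rt) retains the alkene geometry and gives TMS-enyne F4.
- Bu4NF removes the C-silyl and both O-silyl groups, and the route is rejoined at diol 28.

Further compounds
F1 | step 13 | 7-epi-hydroxy ester (6R,7S,9R,10S,12R,13S) | CCOC(=O)C[C@H]1O[C@@H]([C@H](CC)O[Si](C)(C)C(C)(C)C)C[C@@H]2OC(C)(C)O[C@@H]2C[C@@H]1O
F2 | step 14 | (7R)-4-nitrobenzoate of 20 | CCOC(=O)C[C@H]1O[C@@H]([C@H](CC)O[Si](C)(C)C(C)(C)C)C[C@@H]2OC(C)(C)O[C@@H]2C[C@H]1OC(=O)c1ccc(cc1)[N+](=O)[O-]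
F3 | step 18 | (Z)-vinyl iodide, 7,13-bis-TBS ether, 9,10-acetonide | I/C=C\C[C@H]1O[C@@H]([C@H](CC)O[Si](C)(C)C(C)(C)C)C[C@@H]2OC(C)(C)O[C@@H]2C[C@H]1O[Si](C)(C)C(C)(C)C
F4 | step 18 | (3Z)-1-TMS-enyne, 7,13-bis-TBS ether, 9,10-acetonide | C[Si](C)(C)C#C/C=C\C[C@H]1O[C@@H]([C@H](CC)O[Si](C)(C)C(C)(C)C)C[C@@H]2OC(C)(C)O[C@@H]2C[C@H]1O[Si](C)(C)C(C)(C)C
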